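The carbocycle C4a–C5–C6–C7–C8–C8a of the isochromanone carries hydroxyls on C6 and C8, a methyl on C7 between them and the lactone carbonyl carbon C1 on C8a; one oxidation level lower, this pattern is a 4-carboxylated 2-methylcyclohexane-1,3-dione, the product of a Michael–Claisen annulation. The ring is therefore built last: dimethyl malonate adds to an ethyl enone that already bears the chromon-6-ylmethyl group on its α-carbon and the silyl-protected (R)-2-hydroxypropyl chain on its β-carbon, and Claisen closure follows in the same flask. One operation forms C4a–C8a and C7–C8 and places all four ring substituents; dehydrogenation, lactonisation and cleavage of the peri methyl ether complete the synthesis.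

Key step: step 9

Remark (assumptions): eugenin is treated as a purchasable chromone; isochromanone numbering (C1–C8a) is used for the new ring and chromone positions are named as such; 13 and 14 are drawn as keto tautomers and will be mixtures of enols and ring diastereomers that converge in step 10; direct formylation of eugenin is avoided because C8 competes, so C6 is addressed by iodination ortho to the free 5-OH.

Step 1
Reactants: 1 eugenin (5-hydroxy-7-methoxy-2-methyl-4H-chromen-4-one)
Product: 2 5-hydroxy-6-iodo-7-methoxy-2-methyl-4H-chromen-4-one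
Conditions: BnMe3N·ICl2 (1.05 equiv), CaCO3, CH2Cl2–MeOH, rt
Reagents that add atoms: benzyltrimethylammonium dichloroiodate, C[N+](C)(C)Cc1ccccc1.Cl[I-]Cl
Why: Electrophilic aromatic iodination with a dichloroiodate: the free, chelated 5-OH directs the iodonium equivalent to its only open ortho position, C6, whereas C8 becomes the preferred site only when the 5-oxygen is alkylated, and CaCO3 takes up the HCl.

Step 2
Reactants: 2 5-hydroxy-6-iodo-7-methoxy-2-methyl-4H-chromen-4-one
Product: 3 6-iodo-5,7-dimethoxy-2-methyl-4H-chromen-4-one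
Conditions: MeI (3 equiv), K2CO3, DMF, 50 °C
Reagents that add atoms: iodomethane, CI
Why: Williamson O-methylation of the hydrogen-bonded peri phenol under carbonate conditions with excess MeI, a routine operation on 5-hydroxychromones that masks the phenol for all later basic steps.

Step 3
Reactants: 3 6-iodo-5,7-dimethoxy-2-methyl-4H-chromen-4-one
Product: 4 6-(hydroxymethyl)-5,7-dimethoxy-2-methyl-4H-chromen-4-one
Conditions: Bu3SnCH2OH (1.5 equiv), Pd(PPh3)4 (5 mol %), 1,4-dioxane, 100 °C
Reagents that add atoms: (tributylstannyl)methanol, CCCC[Sn](CCCC)(CCCC)CO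
Why: Stille coupling: the aryl iodide adds oxidatively to zerovalent palladium, the α-oxygenated CH2OH group of the stannane transfers in preference to butyl, and reductive elimination gives the benzylic alcohol in one step.

Step 4
Reactants: 4 6-(hydroxymethyl)-5,7-dimethoxy-2-methyl-4H-chromen-4-one
Product: 5 6-(bromomethyl)-5,7-dimethoxy-2-methyl-4H-chromen-4-one
Conditions: CBr4, PPh3, CH2Cl2, 0 °C
Reagents that add atoms: carbon tetrabromide, BrC(Br)(Br)Br
Why: Appel reaction, which turns the benzylic alcohol into the bromide under neutral conditions and so avoids acid-promoted self-benzylation of the electron-rich chromone ring; the bromide is used crude.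

Step 5
Reactants: 5 6-(bromomethyl)-5,7-dimethoxy-2-methyl-4H-chromen-4-one; 6 diethyl (2-oxobutyl)phosphonate
Product: 7 diethyl [1-(5,7-dimethoxy-2-methyl-4-oxo-4H-chromen-6-yl)-3-oxopentan-2-yl]phosphonate (racemic)
Conditions: 6 (1.3 equiv), NaH (1.2 equiv), THF, 0 °C; then 5, 0 °C → rt
Reagents that add atoms: none
Why: SN2 C-alkylation of the sodium enolate of a β-ketophosphonate by a reactive benzylic bromide, with the phosphonate in slight excess to suppress dialkylation; the new P-bearing centre is racemic and disappears in step 8.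

Step 6
Reactants: 8 methyl (R)-3-hydroxybutanoate
Product: 9 methyl (R)-3-(tert-butyldimethylsilyloxy)butanoate
Conditions: TBSCl, imidazole, DMF, rt
Reagents that add atoms: tert-butyldimethylsilyl chloride, CC(C)(C)[Si](C)(C)Cl
Why: Standard silylation of a secondary alcohol with TBSCl and imidazole, which does not touch the stereocentre.

Step 7
Reactants: 9 methyl (R)-3-(tert-butyldimethylsilyloxy)butanoate
Product: 10 (R)-3-(tert-butyldimethylsilyloxy)butanal
Conditions: i-Bu2AlH (1.05 equiv), CH2Cl2, −78 °C; MeOH quench, aq. KNaC4H4O6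
Reagents that add atoms: none
Why: Partial hydride reduction of the ester to the aldehyde at −78 °C, routine for β-silyloxy esters, with the low temperature holding back over-reduction; the aldehyde is used at once to avoid β-elimination.

Step 8
Reactants: 7 diethyl [1-(5,7-dimethoxy-2-methyl-4-oxo-4H-chromen-6-yl)-3-oxopentan-2-yl]phosphonate; 10 (R)-3-(tert-butyldimethylsilyloxy)butanal
Product: 11 (R,E)-7-(tert-butyldimethylsilyloxy)-4-[(5,7-dimethoxy-2-methyl-4-oxo-4H-chromen-6-yl)methyl]oct-4-en-3-one
Conditions: NaH (1.05 equiv), THF, 0 °C; then 10, 0 → 40 °C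
Reagents that add atoms: none
Why: Horner–Wadsworth–Emmons olefination of an α-substituted β-ketophosphonate with an unhindered aldehyde, expected to give mainly the E enone; the geometry is of no consequence because both isomers lead to the same product in step 9.

Step 9
Reactants: 11 (R,E)-7-(tert-butyldimethylsilyloxy)-4-[(5,7-dimethoxy-2-methyl-4-oxo-4H-chromen-6-yl)methyl]oct-4-en-3-one; 12 dimethyl malonate
Product: 14 methyl 5-[(5,7-dimethoxy-2-methyl-4-oxo-4H-chromen-6-yl)methyl]-3-methyl-2,4-dioxo-6-[(2R)-2-(tert-butyldimethylsilyloxy)propyl]cyclohexane-1-carboxylate (ring centres as a mixture), via Michael adduct 13 (not isolated)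
Conditions: 12 (1.3 equiv), NaOMe (1.1 equiv), MeOH, rt → 65 °C; then aq. HCl to pH 3, 0 °C
Reagents that add atoms: none
Why: The malonate anion adds to the enone β-carbon (future C4a); after proton exchange the enolate on the ethyl side of the ketone (future C7) attacks one of the two equivalent ester carbonyls and expels methoxide, and the 1,3-diketone so formed is deprotonated at once, which draws both equilibria forward. This is the Michael–Claisen (Dieckmann-type) synthesis of cyclohexane-1,3-diones from ethyl alkenyl ketones and malonates, which is known for α-alkylated enones as well. The single new ring, the carbocycle C4a–C5–C6–C7–C8–C8a, closes in the 6-exo-trig mode at the ester carbonyl. The sp3 centres created at C4a, C5, C7 and C8a are under no control and need none, since step 10 removes all of them; the carbinol centre of the side chain lies outside the reacting atoms and keeps the R configuration of the chiral pool. The selectivity needed is chemoselectivity, and the substrate supplies it: the enolate on the C5 side could only close a four-membered ring, O-acylation to an enol lactone is reversed by methoxide whereas C-acylation ends in the stabilised diketone enolate, and the pyranone C2, with two donor substituents, is a far poorer acceptor than the acyclic enone. Malonate is kept in excess over NaOMe so that the medium stays at the basicity of the malonate anion, which disfavours γ-deprotonation with loss of silanolate, and if methoxide should open the pyranone the phenol can cyclise back only through the C8a oxygen, so the acidic work-up restores the chromone.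

Step 10
Reactants: 14 methyl 5-[(5,7-dimethoxy-2-methyl-4-oxo-4H-chromen-6-yl)methyl]-3-methyl-2,4-dioxo-6-[(2R)-2-(tert-butyldimethylsilyloxy)propyl]cyclohexane-1-carboxylate
Product: 15 methyl 5-[(5,7-dimethoxy-2-methyl-4-oxo-4H-chromen-6-yl)methyl]-2,4-dihydroxy-3-methyl-6-[(2R)-2-(tert-butyldimethylsilyloxy)propyl]benzoate
Conditions: DDQ (1.1 equiv), 1,4-dioxane, rt → 60 °C
Reagents that add atoms: none
Why: Quinone dehydrogenation: DDQ takes a hydride from C4a of the enolised dione, a proton is lost and tautomerisation gives the hexasubstituted resorcylate, which removes the four uncontrolled ring stereocentres while the silyl ether, the chromone and the side-chain stereocentre are inert.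

Step 11
Reactants: 15 methyl 5-[(5,7-dimethoxy-2-methyl-4-oxo-4H-chromen-6-yl)methyl]-2,4-dihydroxy-3-methyl-6-[(2R)-2-(tert-butyldimethylsilyloxy)propyl]benzoate
Product: 17 (3R)-5-[(5,7-dimethoxy-2-methyl-4-oxo-4H-chromen-6-yl)methyl]-6,8-dihydroxy-3,7-dimethyl-3,4-dihydro-1H-isochromen-1-one, via hydroxy ester 16 (not isolated)
Conditions: TsOH·H2O (0.3 equiv), MeCN–H2O (10:1), 60 °C
Reagents that add atoms: none
Why: Acid-catalysed hydrolysis of the silyl ether followed by 6-exo-trig lactonisation (intramolecular transesterification) of the freed secondary alcohol onto the ortho methyl ester; the C3–O bond is never broken, so the R configuration is retained.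

Step 12
Reactants: 17 (3R)-5-[(5,7-dimethoxy-2-methyl-4-oxo-4H-chromen-6-yl)methyl]-6,8-dihydroxy-3,7-dimethyl-3,4-dihydro-1H-isochromen-1-one
Product: 18 (3R)-6,8-dihydroxy-5-[(5-hydroxy-7-methoxy-2-methyl-4-oxo-4H-chromen-6-yl)methyl]-3,7-dimethyl-3,4-dihydro-1H-isochromen-1-one (CNP0180307.1)
Conditions: BCl3 (4 equiv), CH2Cl2, −78 → 0 °C; then H2O
Reagents that add atoms: none
Why: Chelation-controlled Lewis-acid ether cleavage: BCl3 binds between the chromone C4 carbonyl and the peri 5-methoxy oxygen and removes only that methyl group, which leaves the 7-methoxy group, the lactone and the stereocentre untouched at low temperature.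

Compound list
1 | eugenin (5-hydroxy-7-methoxy-2-methyl-4H-chromen-4-one) | COc1cc(O)c2c(c1)oc(C)cc2=O | starting material
2 | 5-hydroxy-6-iodo-7-methoxy-2-methyl-4H-chromen-4-one | COc1cc2oc(C)cc(=O)c2c(O)c1I | intermediate
3 | 6-iodo-5,7-dimethoxy-2-methyl-4H-chromen-4-one | COc1cc2oc(C)cc(=O)c2c(OC)c1I | intermediate
4 | 6-(hydroxymethyl)-5,7-dimethoxy-2-methyl-4H-chromen-4-one | COc1cc2oc(C)cc(=O)c2c(OC)c1CO | intermediate
5 | 6-(bromomethyl)-5,7-dimethoxy-2-methyl-4H-chromen-4-one | COc1cc2oc(C)cc(=O)c2c(OC)c1CBr | intermediate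
6 | diethyl (2-oxobutyl)phosphonate | CCOP(=O)(CC(=O)CC)OCC | starting material
7 | diethyl [1-(5,7-dimethoxy-2-methyl-4-oxo-4H-chromen-6-yl)-3-oxopentan-2-yl]phosphonate (racemic at the P-bearing carbon) | CCOP(=O)(OCC)C(Cc1c(OC)cc2oc(C)cc(=O)c2c1OC)C(=O)CC | intermediate
8 | methyl (R)-3-hydroxybutanoate | COC(=O)C[C@@H](C)O | starting material
9 | methyl (R)-3-(tert-butyldimethylsilyloxy)butanoate | COC(=O)C[C@@H](C)O[Si](C)(C)C(C)(C)C | intermediate
10 | (R)-3-(tert-butyldimethylsilyloxy)butanal | O=CC[C@@H](C)O[Si](C)(C)C(C)(C)C | intermediate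
11 | (R,E)-7-(tert-butyldimethylsilyloxy)-4-[(5,7-dimethoxy-2-methyl-4-oxo-4H-chromen-6-yl)methyl]oct-4-en-3-one | CCC(=O)/C(Cc1c(OC)cc2oc(C)cc(=O)c2c1OC)=C/C[C@@H](C)O[Si](C)(C)C(C)(C)C | intermediate
12 | dimethyl malonate | COC(=O)CC(=O)OC | starting material
13 | Michael adduct, not isolated: dimethyl 2-[(2R)-2-(tert-butyldimethylsilyloxy)-5-[(5,7-dimethoxy-2-methyl-4-oxo-4H-chromen-6-yl)methyl]-6-oxooctan-4-yl]propanedioate (C4 and C5 of the chain uncontrolled) | COC(=O)C(C(=O)OC)C(C[C@@H](C)O[Si](C)(C)C(C)(C)C)C(Cc1c(OC)cc2oc(C)cc(=O)c2c1OC)C(=O)CC | intermediate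
14 | methyl 5-[(5,7-dimethoxy-2-methyl-4-oxo-4H-chromen-6-yl)methyl]-3-methyl-2,4-dioxo-6-[(2R)-2-(tert-butyldimethylsilyloxy)propyl]cyclohexane-1-carboxylate (ring centres uncontrolled) | COC(=O)C1C(=O)C(C)C(=O)C(Cc2c(OC)cc3oc(C)cc(=O)c3c2OC)C1C[C@@H](C)O[Si](C)(C)C(C)(C)C | intermediate
15 | methyl 5-[(5,7-dimethoxy-2-methyl-4-oxo-4H-chromen-6-yl)methyl]-2,4-dihydroxy-3-methyl-6-[(2R)-2-(tert-butyldimethylsilyloxy)propyl]benzoate | COC(=O)c1c(O)c(C)c(O)c(Cc2c(OC)cc3oc(C)cc(=O)c3c2OC)c1C[C@@H](C)O[Si](C)(C)C(C)(C)C | intermediate
16 | hydroxy ester, not isolated: methyl 5-[(5,7-dimethoxy-2-methyl-4-oxo-4H-chromen-6-yl)methyl]-2,4-dihydroxy-6-[(2R)-2-hydroxypropyl]-3-methylbenzoate | COC(=O)c1c(O)c(C)c(O)c(Cc2c(OC)cc3oc(C)cc(=O)c3c2OC)c1C[C@@H](C)O | intermediate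
17 | (3R)-5-[(5,7-dimethoxy-2-methyl-4-oxo-4H-chromen-6-yl)methyl]-6,8-dihydroxy-3,7-dimethyl-3,4-dihydro-1H-isochromen-1-one | COc1cc2oc(C)cc(=O)c2c(OC)c1Cc1c(O)c(C)c(O)c2c1C[C@@H](C)OC2=O | intermediate
18 | (3R)-6,8-dihydroxy-5-[(5-hydroxy-7-methoxy-2-methyl-4-oxo-4H-chromen-6-yl)methyl]-3,7-dimethyl-3,4-dihydro-1H-isochromen-1-one (CNP0180307.1) | COc1cc2oc(C)cc(=O)c2c(O)c1Cc1c(O)c(C)c(O)c2c1C[C@@H](C)OC2=O | target

Total step count: 12.
Longest linear sequence: 10 steps (1, 2, 3, 4, 5, 8, 9, 10, 11, 12, from eugenin); steps 6 and 7 form the short side branch.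

Steps most likely to fail

First, step 9, the annulation. The conjugate addition to the α,β-disubstituted enone may be slow and reversible, so that the adduct reverts before the Claisen closure. Prolonged exposure to methoxide may also open the pyranone or expel silanolate from the γ-deprotonated enone. The fallback takes the chromone and the α-branch out of the annulation and makes the C5–CH2 bond afterwards by Friedel–Crafts benzylation. It sets out from 6 and 10 and comes back to the route at 17.
- Olefination of 6 with 10 (NaH, THF) should give (R,E)-7-(tert-butyldimethylsilyloxy)oct-4-en-3-one F1, an unhindered enone of the kind for which the malonate annulation is routine.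
- Compound 12 and NaOMe in MeOH should convert F1, through dimethyl 2-[(2R)-2-(tert-butyldimethylsilyloxy)-6-oxooctan-4-yl]propanedioate F2 (not isolated), into methyl 3-methyl-2,4-dioxo-6-[(2R)-2-(tert-butyldimethylsilyloxy)propyl]cyclohexane-1-carboxylate F3.
- DDQ as in step 10 should give methyl 2,4-dihydroxy-3-methyl-6-[(2R)-2-(tert-butyldimethylsilyloxy)propyl]benzoate F4.
- TsOH in aqueous MeCN as in step 11 should lead, through methyl 2,4-dihydroxy-6-[(2R)-2-hydroxypropyl]-3-methylbenzoate F5 (not isolated), to (3R)-6,8-dihydroxy-3,7-dimethyl-3,4-dihydro-1H-isochromen-1-one F6.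
- C5 is the only unsubstituted aromatic position of F6 and lies ortho and para to its two hydroxyls. Acid-catalysed benzylation with alcohol 4 (catalytic TsOH, MeCN, F6 in excess to suppress self-condensation of 4) should therefore give 17 directly, and step 12 follows unchanged.

Second, step 10, the dehydrogenation. Once the electron-rich resorcinol has formed, over-oxidation at the doubly benzylic methylene may set in, or the diketone enol may add to the quinone through oxygen or carbon instead of transferring hydride. The fallback is halogenation followed by dehydrohalogenation; it sets out from 14 and comes back at 15.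
- N-Chlorosuccinimide (1.0 equiv, CH2Cl2, 0 °C) should chlorinate the diketone carbon C7 far faster than the chromone ring. The product is methyl 3-chloro-5-[(5,7-dimethoxy-2-methyl-4-oxo-4H-chromen-6-yl)methyl]-3-methyl-2,4-dioxo-6-[(2R)-2-(tert-butyldimethylsilyloxy)propyl]cyclohexane-1-carboxylate F7.
- LiCl and Li2CO3 in DMF at 90 °C should then remove HCl through the C5 enol and, after tautomerisation, give 15. The carbonate keeps the medium from turning acidic, so the silyl ether should survive.

Third, step 3, the hydroxymethylation. Transmetalation of the sp3 stannane at an arylpalladium centre flanked by two methoxy groups may be slow, so that protodeiodination and homocoupling take over. The fallback is reductive carbonylation; it sets out from 3 and comes back at 4.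
- CO (1 atm), Et3SiH, Pd(OAc)2 with dppf, Na2CO3, DMF, 80 °C should give 5,7-dimethoxy-2-methyl-4-oxo-4H-chromene-6-carbaldehyde F8, because CO insertion is little affected by ortho substituents.
- NaBH4 (0.3 equiv, MeOH–CH2Cl2, −20 °C) should reduce the aldehyde ahead of the vinylogous ester carbonyl of the chromone and give 4.

Further compounds
F1 | step 9 | (R,E)-7-(tert-butyldimethylsilyloxy)oct-4-en-3-one | CCC(=O)/C=C/C[C@@H](C)O[Si](C)(C)C(C)(C)C
F2 | step 9 | dimethyl 2-[(2R)-2-(tert-butyldimethylsilyloxy)-6-oxooctan-4-yl]propanedioate (not isolated) | COC(=O)C(C(=O)OC)C(C[C@@H](C)O[Si](C)(C)C(C)(C)C)CC(=O)CC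
F3 | step 9 | methyl 3-methyl-2,4-dioxo-6-[(2R)-2-(tert-butyldimethylsilyloxy)propyl]cyclohexane-1-carboxylate | COC(=O)C1C(=O)C(C)C(=O)CC1C[C@@H](C)O[Si](C)(C)C(C)(C)C
F4 | step 9 | methyl 2,4-dihydroxy-3-methyl-6-[(2R)-2-(tert-butyldimethylsilyloxy)propyl]benzoate | COC(=O)c1c(O)c(C)c(O)cc1C[C@@H](C)O[Si](C)(C)C(C)(C)C
F5 | step 9 | methyl 2,4-dihydroxy-6-[(2R)-2-hydroxypropyl]-3-methylbenzoate (not isolated) | COC(=O)c1c(O)c(C)c(O)cc1C[C@@H](C)O
F6 | step 9 | (3R)-6,8-dihydroxy-3,7-dimethyl-3,4-dihydro-1H-isochromen-1-one | Cc1c(O)cc2C[C@@H](C)OC(=O)c2c1O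
F7 | step 10 | methyl 3-chloro-5-[(5,7-dimethoxy-2-methyl-4-oxo-4H-chromen-6-yl)methyl]-3-methyl-2,4-dioxo-6-[(2R)-2-(tert-butyldimethylsilyloxy)propyl]cyclohexane-1-carboxylate | COC(=O)C1C(=O)C(C)(Cl)C(=O)C(Cc2c(OC)cc3oc(C)cc(=O)c3c2OC)C1C[C@@H](C)O[Si](C)(C)C(C)(C)C
F8 | step 3 | 5,7-dimethoxy-2-methyl-4-oxo-4H-chromene-6-carbaldehyde | COc1cc2oc(C)cc(=O)c2c(OC)c1C=O
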